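The numbers in the tables were generated by integration from invented constants, and the scatter is random.

Early on, starting material falls alike in the autumn and summer runs, which differ in their reagent charge; the flask asked about has a reagent charge between theirs.

| flask | starting material | reagent | free catalyst | second catalyst | remark | time |
|---|---|---|---|---|---|---|
| autumn | 0.050 M | 0.045 M | 2.7 mM | 0.45 mM | run made earlier |  |
| summer | 0.050 M | 0.18 M | 2.7 mM | 0.45 mM | run made earlier |  |
| flask | 0.050 M | 0.0900 M | 2.7 mM | 0.45 mM |  | 10 h |

- autumn (time / h: intermediate / %, target / %, starting material / %): 0.133: 17.4, 0.1, 78.6; 0.250: 26.8, 0.5, 65.1; 0.500: 32.6, 1.5, 41.3; 1.33: 17.1, 5.0, 8.8; 2.50: 3.5, 6.4, 1.3; 6.00: 0, 5.8, 0; 12.0: 0.4, 6.0, 1.0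
- summer (time / h: intermediate / %, target / %, starting material / %): 0.133: 17.8, 0, 78.4; 0.250: 26.3, 2.3, 64.9; 0.500: 30.8, 4.9, 41.2; 1.33: 16.9, 11.2, 9.9; 2.50: 4.1, 12.2, 1.6; 6.00: 0, 12.6, 0.3; 12.0: 0.2, 12.0, 0.6

(scatter of a reading: 0.5 percentage points)

- what was read earlier has a scatter of 0.5 percentage points, one standard deviation
- what may be going on: starting material + free catalyst -> free catalyst + intermediate; reagent + second catalyst + intermediate -> second catalyst + target; 2 reagent -> homo dimer; intermediate -> side product

- when, up to 10 h, the flask holds most intermediate
- the amount of intermediate, in percent of the starting material charged, at that time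

At 0.500 h starting material reads 41.3% in autumn and 41.2% in summer, which gives a pseudo-first-order constant

k_A = 1.77 h⁻¹.

Yet summer's target ends at twice autumn's, while its intermediate at 0.500 h lies only 1.8 percentage points lower. The two agree once the shares are compared: summer's target holds 12.0% of the charge, less than the remainder, so a larger target branch moves the total loss of intermediate little.

At the top of the intermediate curve, making equals loss, so [starting material]/[intermediate] there equals the loss constant over k_A. The readings nearest the top give 1.27 in autumn and 1.34 in summer. Reagent falls during a run, so the loss constant is replaced by one mean value. In the proposed scheme the loss constant of intermediate is a first-order term plus a term proportional to reagent, so the ratio is taken as a straight line in the reagent charge. The flask's charge stands a third of the way from autumn's to summer's, which gives 1.29, the estimated loss-to-making ratio ρ. For constant ρ: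

t_max = ln ρ / (k_A(ρ − 1)) = 0.496 h

[intermediate]_max = (1/ρ)^(ρ/(ρ − 1)) = 32.2%

Either run's own ratio in place of the interpolated one gives 31.6% to 32.5%, an estimate of how far the choice of ratio moves the answer, not a bound on its error.

The forecast gives 0.5 h and 32%: “Most of that loss is the reagent-independent side reaction”. The flask gives 0.503 h and 31.6%.

    starting material + free catalyst → free catalyst + intermediate (k = 0.180 L mol⁻¹ s⁻¹)
    reagent + second catalyst + intermediate → second catalyst + target (k = 2.80 L² mol⁻² s⁻¹)
    2 reagent → homo dimer (k = 0.00190 L mol⁻¹ s⁻¹)
    intermediate → side product (k = 5.70 × 10⁻⁴ s⁻¹)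

At 0.503 h the flask's starting material over intermediate stands at 1.31, beside the ρ of 1.29. The neighbouring flask has 0.0011 M of free catalyst instead of 2.7 mM. The first step is proportional to free catalyst, so with the loss constant held, that flask's ratio is

ρ′ = ρ[free catalyst]/[free catalyst]′ = 3.17,

and the same expression gives 18.5%. That neighbouring flask holds 18.3% of intermediate at its top.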